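**Retrosynthetic overview**

1. Numbering: chain C1=C2–C3(CH3)(OH)–C4–C5–C6; ring C6(H)–C7(CH3)(OH)–C8–C9–C10(Br)–C11(CH3)(C12–C13–C14=C15), with C11 bonded back to C6.
2. The plan rests on the vicinal pair C6 (tertiary CH) and C11 (quaternary C) of the only ring, the cyclohexane C6–C11, in which the C7 oxygen and the C10 heteroatom stand 1,4. Cutting C6–C11 and C9–C10 gives a (Z)-2-silyloxydiene C6=C7(OSi)–C8=C9 and an (E)-β,β-dialkyl nitroalkene O2N–C10=C11.
3. After ring formation: enol ether to C7 ketone to C7 methyl carbinol; nitro to C10 ketone to axial alcohol to equatorial bromide (inversion); desilylation at C3–O.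
4. The diene comes from (S)-linalool (C1–C6, which brings the C3 centre) and acrolein (C7–C9); the nitroalkene comes from 6-methylhept-5-en-2-one and nitromethane.
5. Ring order: the single carbocycle is closed in step 9; no other ring is formed.

Key step: step 9

Assumption: the sense of face selection by a chiral hydrogen-bond donor on a β,β-dialkyl nitroalkene cannot be predicted. The enantiomer of the catalyst that delivers 16 is fixed in a pilot run, and the route is written for it. The remote C3 centre is assumed to exert no bias.

**Route**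

Step 1
Reactants: 1 (S)-linalool
Product: 2 (3S)-3,7-dimethyl-3-(triethylsilyloxy)octa-1,6-diene
Conditions: TESOTf, 2,6-lutidine, CH2Cl2, −78 → 0 °C
Reagents that add atoms: triethylsilyl trifluoromethanesulfonate, CC[Si](CC)(CC)OS(=O)(=O)C(F)(F)F
Why: O-silylation of the hindered tertiary allylic alcohol with a silyl triflate and a hindered base should be clean, leaves the C3 centre untouched and masks the only protic group for the organometallic steps.

Step 2
Reactants: 2 (3S)-3,7-dimethyl-3-(triethylsilyloxy)octa-1,6-diene
Product: 4 (4S)-4-methyl-4-(triethylsilyloxy)hex-5-en-1-ol, via aldehyde 3 (not isolated)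
Conditions: O3, CH2Cl2/MeOH, Sudan Red 7B (indicator), −78 °C; then NaBH4, −78 → 0 °C
Reagents that add atoms: ozone, [O-][O+]=O
Why: In this ozonolysis with reductive work-up, ozone should cleave the electron-rich trisubstituted alkene well before the hindered vinyl group next to the C–O bond (the dye marks the end point), and borohydride reduces the aldehyde and the peroxidic co-product in the same flask.

Step 3
Reactants: 4 (4S)-4-methyl-4-(triethylsilyloxy)hex-5-en-1-ol
Product: 5 (3S)-6-bromo-3-methyl-3-(triethylsilyloxy)hex-1-ene
Conditions: CBr4, PPh3, CH2Cl2, 0 °C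
Reagents that add atoms: carbon tetrabromide, BrC(Br)(Br)Br
Why: The Appel reaction converts the primary alcohol into the bromide by SN2 displacement of the alkoxyphosphonium ion under neutral conditions that the tertiary allylic silyl ether should tolerate.

Step 4
Reactants: 5 (3S)-6-bromo-3-methyl-3-(triethylsilyloxy)hex-1-ene, 6 acrolein
Product: 8 (7S)-7-methyl-7-(triethylsilyloxy)nona-1,8-dien-3-ol (both C3 epimers), via Grignard reagent 7 (not isolated)
Conditions: Mg, THF, 40 °C; then 6, THF, −78 °C; aq NH4Cl
Reagents that add atoms: none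
Why: The primary Grignard reagent (a pent-4-enyl-type organometallic that has no favourable cyclisation or β-elimination path) should add 1,2 to acrolein, and the new carbinol centre is irrelevant because it is oxidised in the next step.

Step 5
Reactants: 8 (7S)-7-methyl-7-(triethylsilyloxy)nona-1,8-dien-3-ol
Product: 9 (7S)-7-methyl-7-(triethylsilyloxy)nona-1,8-dien-3-one
Conditions: Dess–Martin periodinane, CH2Cl2, 0 → 25 °C
Reagents that add atoms: none
Why: Dess–Martin oxidation of the secondary allylic alcohol gives the vinyl ketone under nearly neutral, non-nucleophilic conditions, which should avoid conjugate addition to the sensitive enone.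

Step 6
Reactants: 9 (7S)-7-methyl-7-(triethylsilyloxy)nona-1,8-dien-3-one
Product: 10 (3Z,7S)-3-(tert-butyldimethylsilyloxy)-7-methyl-7-(triethylsilyloxy)nona-1,3,8-triene
Conditions: TBSOTf, Et3N, Et2O, −78 → 0 °C
Reagents that add atoms: tert-butyldimethylsilyl trifluoromethanesulfonate, CC(C)(C)[Si](C)(C)OS(=O)(=O)C(F)(F)F
Why: Soft enolisation (silyl triflate and amine) can only engage the α'-CH2 (C6) and should give the cross-conjugated silyl dienol ether with Z geometry, because the isomer with the C5 chain cis to the vinyl group suffers allylic strain; Z places the chain in the outside position of the diene.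

Step 7
Reactants: 11 6-methylhept-5-en-2-one, 12 nitromethane
Product: 13 2,6-dimethyl-1-nitrohept-5-en-2-ol (racemic)
Conditions: 12 (10 equiv, as solvent), 1,1,3,3-tetramethylguanidine (0.2 equiv), 25 °C
Reagents that add atoms: none
Why: The Henry (nitroaldol) addition to the methyl ketone is reversible and is driven by the excess of nitromethane; the carbinol centre is destroyed in the next step.

Step 8
Reactants: 13 2,6-dimethyl-1-nitrohept-5-en-2-ol
Product: 15 (E)-2,6-dimethyl-1-nitrohepta-1,5-diene, via mesylate 14 (not isolated)
Conditions: MsCl, Et3N, CH2Cl2, −20 → 0 °C; E isomer separated from Z on silica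
Reagents that add atoms: none
Why: Mesylation of the tertiary alcohol and E1cB elimination through the nitronate should give the conjugated nitroalkene as the kinetic product (low temperature and short contact with the amine limit the drift to the β,γ-isomer); the reaction is not expected to be geometrically selective, so the E isomer (nitro cis to methyl) is separated from the Z isomer by chromatography and its geometry confirmed by NOE before use.

Step 9
Reactants: 10 (3Z,7S)-3-(tert-butyldimethylsilyloxy)-7-methyl-7-(triethylsilyloxy)nona-1,3,8-triene, 15 (E)-2,6-dimethyl-1-nitrohepta-1,5-diene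
Product: 16 (4S,5S,6S)-1-(tert-butyldimethylsilyloxy)-5-methyl-5-(4-methylpent-3-enyl)-6-[(3S)-3-methyl-3-(triethylsilyloxy)pent-4-enyl]-4-nitrocyclohex-1-ene
Conditions: 15 (1.5 equiv), N,N'-(trans-cyclohexane-1,2-diyl)bis{N'-[3,5-bis(trifluoromethyl)phenyl]thiourea} (20 mol %, the antipode that gives (4S,5S,6S)-16), 4 Å MS, toluene, 12 kbar, 25 °C
Reagents that add atoms: none
Why: Proposed new method: the reaction is a concerted but asynchronous normal-demand [4+2] cycloaddition in which the diene HOMO, raised by the C7 silyloxy group, meets the nitroalkene LUMO, lowered by double hydrogen bonding of the thiourea to the nitro oxygens, so that the nucleophilic terminus C6 bonds to the β-carbon C11 ahead of the C9–C10 bond. The closest known reaction type is the thermal or hydrogen-bond-donor-catalysed Diels–Alder reaction of 2-silyloxy- and 2-aminodienes with β-monosubstituted nitroalkenes to 4-nitrocyclohexanone derivatives; a β,β-dialkyl nitroalkene that creates a quaternary carbon next to a substituted diene terminus has not been shown, which is why pressure (strongly negative activation volume) is used in place of heat. The six-membered carbocycle C6–C7–C8–C9–C10–C11 is closed by the cycloaddition itself, both new bonds (C6–C11 and C9–C10) being formed suprafacially on each partner. The cis relationship of nitro (C10) and methyl (C11) is carried over from the (E)-alkene, and the cis relationship of the C6 side chain and the C11 methyl follows from the (Z)-enol ether (chain outside) reacting through the transition state with nitro endo, in which the small methyl and not the homoprenyl group lies under the silyloxy-bearing C7. The absolute configuration of C6, C10 and C11 is left to the catalyst, which shields one face of the bound nitroalkene, since the C3 centre is too far away to differentiate the diene faces. The step needs 1,4-regiochemistry of oxygen and nitrogen (secured by the silyloxy group), endo selectivity (nitro preference reinforced by the size difference at C11) and face selectivity (catalyst only).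

Step 10
Reactants: 16 (the cycloadduct of step 9)
Product: 17 (2S,3S,4S)-3-methyl-3-(4-methylpent-3-enyl)-2-[(3S)-3-methyl-3-(triethylsilyloxy)pent-4-enyl]-4-nitrocyclohexan-1-one
Conditions: TBAF (1.1 equiv), AcOH (1.5 equiv), THF, −78 → −40 °C
Reagents that add atoms: none
Why: Fluoride should cleave the silyl enol ether far faster than the tertiary alkyl triethylsilyl ether, and acetic acid protonates the enolate at C8 at once, so no base remains to epimerise C6 or to form the nitronate.

Step 11
Reactants: 17 (the nitro ketone of step 10)
Product: 19 (1R,2S,3S)-1,3-dimethyl-3-(4-methylpent-3-enyl)-2-[(3S)-3-methyl-3-(triethylsilyloxy)pent-4-enyl]-4-nitrocyclohexan-1-ol (C4 epimers), via cerium nitronate 18 (not isolated)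
Conditions: MeMgBr (3 equiv), CeCl3 (3 equiv), THF, −78 °C; then AcOH, −78 → 0 °C
Reagents that add atoms: methylmagnesium bromide, C[Mg]Br
Why: In this organocerium carbonyl addition the first equivalent deprotonates C10–H to the nitronate, which masks that position, and the second should add to the C7 ketone by equatorial attack from the face opposite the C6 side chain and the syn-axial C11 methyl, setting C7 with the hydroxyl cis to the side chain; the weakly basic cerium reagent suppresses enolisation.

Step 12
Reactants: 19 (the nitro alcohol of step 11)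
Product: 21 (2S,3S,4R)-4-hydroxy-2,4-dimethyl-2-(4-methylpent-3-enyl)-3-[(3S)-3-methyl-3-(triethylsilyloxy)pent-4-enyl]cyclohexan-1-one, via sodium nitronate 20 (not isolated)
Conditions: NaOMe, MeOH, 0 °C; then TiCl3, NH4OAc, H2O/THF (pH 5–6), 25 °C
Reagents that add atoms: water, O
Why: In the reductive (TiCl3) variant of the Nef reaction the nitronate is reduced to the imine, which is hydrolysed at nearly neutral pH to the C10 ketone; these conditions should spare the alkenes, the tertiary alcohol and the silyl ether, and both C10 epimers converge.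

Step 13
Reactants: 21 (the hydroxy ketone of step 12)
Product: 22 (1R,2S,3S,4R)-1,3-dimethyl-3-(4-methylpent-3-enyl)-2-[(3S)-3-methyl-3-(triethylsilyloxy)pent-4-enyl]cyclohexane-1,4-diol
Conditions: LiBH(sec-Bu)3, THF, −78 °C; then NaOH, H2O2, 0 °C
Reagents that add atoms: none
Why: The bulky trialkylborohydride should deliver hydride along the equatorial trajectory, as it does with 2,2-disubstituted cyclohexanones, the axial path being closed to it by the axial hydrogens at C6 and C8; this gives the axial C10 alcohol trans to the C11 methyl.

Step 14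
Reactants: 22 (the diol of step 13)
Product: 23 (1R,2S,3S,4S)-4-bromo-1,3-dimethyl-3-(4-methylpent-3-enyl)-2-[(3S)-3-methyl-3-(triethylsilyloxy)pent-4-enyl]cyclohexan-1-ol
Conditions: CBr4, PPh3, 2,6-lutidine, CH2Cl2, 0 → 25 °C
Reagents that add atoms: carbon tetrabromide, BrC(Br)(Br)Br
Why: In the Appel reaction bromide displaces the axial alkoxyphosphonium group with inversion to give the equatorial C10 bromide cis to the C11 methyl, while the tertiary C7 hydroxyl, syn-axial to that methyl, should be too hindered to be activated at a comparable rate.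

Step 15
Reactants: 23 (the silyl-protected bromide of step 14)
Product: 24 (1R,2S,3S,4S)-4-bromo-2-[(3S)-3-hydroxy-3-methylpent-4-enyl]-1,3-dimethyl-3-(4-methylpent-3-enyl)cyclohexan-1-ol (CNP0237376.1)
Conditions: HF·pyridine, pyridine, THF, 0 → 25 °C
Reagents that add atoms: none
Why: Buffered fluoride desilylation should free the tertiary allylic alcohol without ionising it, and the equatorial bromide, which has no antiperiplanar hydrogen, is not expected to eliminate; no stereocentre is touched.

**Compound list**

1 | (S)-linalool, (3S)-3,7-dimethylocta-1,6-dien-3-ol | C=C[C@@](C)(O)CCC=C(C)C | starting material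
2 | (3S)-3,7-dimethyl-3-(triethylsilyloxy)octa-1,6-diene | C=C[C@@](C)(O[Si](CC)(CC)CC)CCC=C(C)C | intermediate
3 | (4S)-4-methyl-4-(triethylsilyloxy)hex-5-enal (not isolated) | C=C[C@@](C)(O[Si](CC)(CC)CC)CCC=O | intermediate
4 | (4S)-4-methyl-4-(triethylsilyloxy)hex-5-en-1-ol | C=C[C@@](C)(O[Si](CC)(CC)CC)CCCO | intermediate
5 | (3S)-6-bromo-3-methyl-3-(triethylsilyloxy)hex-1-ene | C=C[C@@](C)(O[Si](CC)(CC)CC)CCCBr | intermediate
6 | acrolein | C=CC=O | starting material
7 | [(4S)-4-methyl-4-(triethylsilyloxy)hex-5-enyl]magnesium bromide (not isolated) | C=C[C@@](C)(O[Si](CC)(CC)CC)CCC[Mg]Br | intermediate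
8 | (7S)-7-methyl-7-(triethylsilyloxy)nona-1,8-dien-3-ol (both C3 epimers) | C=C[C@@](C)(O[Si](CC)(CC)CC)CCCC(O)C=C | intermediate
9 | (7S)-7-methyl-7-(triethylsilyloxy)nona-1,8-dien-3-one | C=C[C@@](C)(O[Si](CC)(CC)CC)CCCC(=O)C=C | intermediate
10 | (3Z,7S)-3-(tert-butyldimethylsilyloxy)-7-methyl-7-(triethylsilyloxy)nona-1,3,8-triene | C=C[C@@](C)(O[Si](CC)(CC)CC)CC/C=C(O[Si](C)(C)C(C)(C)C)/C=C | intermediate
11 | 6-methylhept-5-en-2-one | CC(=O)CCC=C(C)C | starting material
12 | nitromethane | C[N+](=O)[O-] | starting material
13 | 2,6-dimethyl-1-nitrohept-5-en-2-ol (racemic) | CC(O)(C[N+](=O)[O-])CCC=C(C)C | intermediate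
14 | 2,6-dimethyl-1-nitrohept-5-en-2-yl methanesulfonate (racemic, not isolated) | CC(OS(C)(=O)=O)(C[N+](=O)[O-])CCC=C(C)C | intermediate
15 | (E)-2,6-dimethyl-1-nitrohepta-1,5-diene | [O-][N+](=O)/C=C(\C)CCC=C(C)C | intermediate
16 | (4S,5S,6S)-1-(tert-butyldimethylsilyloxy)-5-methyl-5-(4-methylpent-3-enyl)-6-[(3S)-3-methyl-3-(triethylsilyloxy)pent-4-enyl]-4-nitrocyclohex-1-ene | C=C[C@@](C)(O[Si](CC)(CC)CC)CC[C@H]1[C@](C)(CCC=C(C)C)[C@@H]([N+](=O)[O-])CC=C1O[Si](C)(C)C(C)(C)C | intermediate
17 | (2S,3S,4S)-3-methyl-3-(4-methylpent-3-enyl)-2-[(3S)-3-methyl-3-(triethylsilyloxy)pent-4-enyl]-4-nitrocyclohexan-1-one | C=C[C@@](C)(O[Si](CC)(CC)CC)CC[C@H]1[C@](C)(CCC=C(C)C)[C@@H]([N+](=O)[O-])CCC1=O | intermediate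
18 | dichlorocerium nitronate of ketone 17 (not isolated) | C=C[C@@](C)(O[Si](CC)(CC)CC)CC[C@H]1[C@](C)(CCC=C(C)C)C(=[N+]([O-])[O-])CCC1=O.[Ce+3].[Cl-].[Cl-] | intermediate
19 | (1R,2S,3S)-1,3-dimethyl-3-(4-methylpent-3-enyl)-2-[(3S)-3-methyl-3-(triethylsilyloxy)pent-4-enyl]-4-nitrocyclohexan-1-ol (C4 epimers) | C=C[C@@](C)(O[Si](CC)(CC)CC)CC[C@H]1[C@](C)(CCC=C(C)C)C([N+](=O)[O-])CC[C@@]1(C)O | intermediate
20 | sodium nitronate of nitro alcohol 19 (not isolated) | C=C[C@@](C)(O[Si](CC)(CC)CC)CC[C@H]1[C@](C)(CCC=C(C)C)C(=[N+]([O-])[O-])CC[C@@]1(C)O.[Na+] | intermediate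
21 | (2S,3S,4R)-4-hydroxy-2,4-dimethyl-2-(4-methylpent-3-enyl)-3-[(3S)-3-methyl-3-(triethylsilyloxy)pent-4-enyl]cyclohexan-1-one | C=C[C@@](C)(O[Si](CC)(CC)CC)CC[C@H]1[C@](C)(CCC=C(C)C)C(=O)CC[C@@]1(C)O | intermediate
22 | (1R,2S,3S,4R)-1,3-dimethyl-3-(4-methylpent-3-enyl)-2-[(3S)-3-methyl-3-(triethylsilyloxy)pent-4-enyl]cyclohexane-1,4-diol | C=C[C@@](C)(O[Si](CC)(CC)CC)CC[C@H]1[C@](C)(CCC=C(C)C)[C@H](O)CC[C@@]1(C)O | intermediate
23 | (1R,2S,3S,4S)-4-bromo-1,3-dimethyl-3-(4-methylpent-3-enyl)-2-[(3S)-3-methyl-3-(triethylsilyloxy)pent-4-enyl]cyclohexan-1-ol | C=C[C@@](C)(O[Si](CC)(CC)CC)CC[C@H]1[C@](C)(CCC=C(C)C)[C@@H](Br)CC[C@@]1(C)O | intermediate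
24 | (1R,2S,3S,4S)-4-bromo-2-[(3S)-3-hydroxy-3-methylpent-4-enyl]-1,3-dimethyl-3-(4-methylpent-3-enyl)cyclohexan-1-ol | C=C[C@@](C)(O)CC[C@H]1[C@](C)(CCC=C(C)C)[C@@H](Br)CC[C@@]1(C)O | target

**Step count**

Total: 15 steps. Longest linear sequence: 13 steps (steps 1–6 and 9–15); steps 7–8 form the nitroalkene branch.

**Steps most likely to fail**

1. Step 9 (the step that carries the label). The cycloaddition may stall because the C6–C11 bond joins a substituted diene terminus to a fully substituted alkene carbon. The exo mode or addition to the wrong alkene face may compete, and the nitroalkene may react as a heterodiene with the enol ether. Incomplete face selection would give the two ring diastereomers relative to C3. The fallback is a stepwise anionic double Michael addition, each stage of which is a known reaction type. It leaves the route at enone 9 and uses nitroalkene 15. LDA in THF at −78 °C converts 9 into the cross-conjugated lithium dienolate F1, which adds through C6 to the β-carbon C11 of 15. After a quench with aq NH4Cl the open-chain δ-nitro enone F2 is taken up with catalytic DBU, and the nitronate closes onto the vinyl ketone (C10 to C9). Without a catalyst to choose the face, nitro ketone 17 would be accompanied by its stereoisomers and would have to be separated by chromatography. The route is rejoined at 17.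

2. Step 14. Elimination towards C9, a 1,2-methyl shift from C11, or activation of the tertiary C7 hydroxyl may outrun displacement at the neopentyl-type C10. The fallback separates activation from displacement and sets out from diol 22. Sulfonylation of the secondary hydroxyl with ClCH2SO2Cl and pyridine at 0 °C should give the C10 chloromethanesulfonate F3, a small and strongly activated leaving group known for SN2 reactions at hindered secondary carbons. LiBr in DMF at 50 °C then displaces it with inversion and gives bromide 23, where the route is rejoined.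

3. Step 12. The reduction may stop at the oxime stage at the hindered C10, or the aqueous medium may cleave the silyl ether or ionise the tertiary allylic C3–O bond. The fallback replaces the Nef reaction by reduction and oxidative deamination and sets out from nitro alcohol 19. Al(Hg) in wet THF should reduce the nitro group to the primary amine F4. Condensation of F4 with 3,5-di-tert-butyl-1,2-benzoquinone and prototropic shift give, without isolation, the ketimine F5. Hydrolysis of F5 with aqueous oxalic acid gives hydroxy ketone 21, where the route is rejoined.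

**Further compounds**

F1 | step 9 | lithium (7S)-7-methyl-7-(triethylsilyloxy)nona-1,3,8-trien-3-olate (lithium dienolate of 9) | C=C[C@@](C)(O[Si](CC)(CC)CC)CCC=C([O-])C=C.[Li+]
F2 | step 9 | (7S)-4-(2,6-dimethyl-1-nitrohept-5-en-2-yl)-7-methyl-7-(triethylsilyloxy)nona-1,8-dien-3-one (stereoisomers at C4 and at the quaternary carbon) | C=C[C@@](C)(O[Si](CC)(CC)CC)CCC(C(=O)C=C)C(C)(C[N+](=O)[O-])CCC=C(C)C
F3 | step 14 | C10 chloromethanesulfonate of diol 22 | C=C[C@@](C)(O[Si](CC)(CC)CC)CC[C@H]1[C@](C)(CCC=C(C)C)[C@H](OS(=O)(=O)CCl)CC[C@@]1(C)O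
F4 | step 12 | (1R,2S,3S)-4-amino-1,3-dimethyl-3-(4-methylpent-3-enyl)-2-[(3S)-3-methyl-3-(triethylsilyloxy)pent-4-enyl]cyclohexan-1-ol (C4 epimers) | C=C[C@@](C)(O[Si](CC)(CC)CC)CC[C@H]1[C@](C)(CCC=C(C)C)C(N)CC[C@@]1(C)O
F5 | step 12 | C10 ketimine of 2-amino-4,6-di-tert-butylphenol derived from F4 | C=C[C@@](C)(O[Si](CC)(CC)CC)CC[C@H]1[C@](C)(CCC=C(C)C)C(=Nc2cc(C(C)(C)C)cc(C(C)(C)C)c2O)CC[C@@]1(C)O
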